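**Strategy**

Everything rests on cutting the C1–C2 bond of the propane linker, between the benzylic CH2 of ring C (the 4-hydroxybenzyl ring) and the methyl-bearing CH on ring B (the trisubstituted phenol ring). Because this CH is benzylic to ring B, its chloride is turned by nickel into a planar radical; a nickel/pybox Negishi coupling with a benzylzinc reagent therefore joins the two fragments and sets the (R) centre in one operation, funnelling both epimers of the chloride into one configuration. The precursor is the complete all-cis 2,5-diaryl-3,4-dimethyloxolane, benzyl-protected, carrying a 1-chloroethyl group (epimer mixture) on ring B; the oxolane is built from desymmetrised meso-2,3-dimethylsuccinic anhydride.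

Key step: step 10

Assumption: the sense of induction of (S,S)-i-Pr-pybox (step 10) is taken as drawn; if a first run shows the opposite sense, the mirror-image ligand is used and nothing else changes. In step 2, the t-Bu-PHOX antipode that furnishes 6, as checked in a first run, is the one used. Ring A is the 4-hydroxyphenyl ring on the oxolane.

**Route**

Step 1
Reactants: 1 meso-2,3-dimethylsuccinic acid
Product: 2 cis-2,3-dimethylsuccinic anhydride
Conditions: AcCl (neat), reflux; evaporation
Reagents that add atoms: none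
Why: Cyclodehydration of a 1,4-diacid with acetyl chloride should close the anhydride without touching the two stereocentres, so the meso acid gives the cis anhydride.

Step 2
Reactants: 2 cis-2,3-dimethylsuccinic anhydride; 3 1-(benzyloxy)-4-bromobenzene
Product: 6 (2S,3R)-4-[4-(benzyloxy)phenyl]-2,3-dimethyl-4-oxobutanoic acid, via aryllithium 4 (not isolated), via arylzinc triflate 5 (not isolated)
Conditions: 3, n-BuLi, THF, −78 °C; Zn(OTf)2, −78 °C to rt; then 2, [Rh(cod)Cl]2 (4 mol %), t-Bu-PHOX (8 mol %; ligand antipode chosen for 6), THF/DMF, 50 °C; 1 M HCl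
Reagents that add atoms: none
Why: Rhodium-catalysed enantioselective desymmetrising cross-coupling of a meso succinic anhydride with an arylzinc reagent, in which the PHOX-bound rhodium inserts into one of the two enantiotopic acyl C–O bonds, so the methyl-bearing carbons keep their relative configuration and take the (2S,3R) sense from the ligand.

Step 3
Reactants: 6 (2S,3R)-4-[4-(benzyloxy)phenyl]-2,3-dimethyl-4-oxobutanoic acid
Product: 7 methyl (2S,3R)-4-[4-(benzyloxy)phenyl]-2,3-dimethyl-4-oxobutanoate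
Conditions: TMSCHN2, MeOH/toluene, 0 °C
Reagents that add atoms: trimethylsilyldiazomethane, C[Si](C)(C)C=[N+]=[N-]
Why: Neutral O-methylation of the carboxylic acid with a diazomethane surrogate should leave the epimerisable centre next to the ketone untouched.

Step 4
Reactants: 7 methyl (2S,3R)-4-[4-(benzyloxy)phenyl]-2,3-dimethyl-4-oxobutanoate
Product: 9 (3S,4R,5S)-5-[4-(benzyloxy)phenyl]-3,4-dimethyloxolan-2-one (all-cis lactone), via hydroxy ester 8 (not isolated)
Conditions: 2-methyl-CBS-oxazaborolidine (20 mol %; the antipode that furnishes the (4S) carbinol), BH3·SMe2, THF, −20 °C; MeOH; then PPTS (cat.), CH2Cl2, rt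
Reagents that add atoms: none
Why: Corey–Bakshi–Shibata reduction, in which the chosen oxazaborolidine treats the aryl group as the large substituent and delivers hydride to the Re face under reagent control (against the Felkin preference of the neighbouring methyl centre) to set the (4S) carbinol, whose lactonisation with retention should give the all-cis lactone.

Step 5
Reactants: 10 2-bromo-4-iodophenol
Product: 11 1-(benzyloxy)-2-bromo-4-iodobenzene
Conditions: BnBr, K2CO3, DMF, rt
Reagents that add atoms: benzyl bromide, BrCc1ccccc1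
Why: Williamson ether synthesis on the phenoxide.

Step 6
Reactants: 9 (3S,4R,5S)-5-[4-(benzyloxy)phenyl]-3,4-dimethyloxolan-2-one; 11 1-(benzyloxy)-2-bromo-4-iodobenzene
Product: 13 (3S,4R,5S)-2-[4-(benzyloxy)-3-bromophenyl]-5-[4-(benzyloxy)phenyl]-3,4-dimethyloxolan-2-ol (lactol, anomer mixture), via aryllithium 12 (not isolated)
Conditions: 11, n-BuLi, THF, −78 °C; then 9, −78 °C; AcOH, −78 °C
Reagents that add atoms: none
Why: Iodine–lithium exchange outruns bromine–lithium exchange at −78 °C, and 1,2-addition of the aryllithium to the lactone should stop at the lithium hemiketalate, which is quenched cold so that the centre next to the carbonyl is not epimerised.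

Step 7
Reactants: 13 (3S,4R,5S)-2-[4-(benzyloxy)-3-bromophenyl]-5-[4-(benzyloxy)phenyl]-3,4-dimethyloxolan-2-ol
Product: 15 (2R,3S,4R,5S)-2-[4-(benzyloxy)-3-bromophenyl]-5-[4-(benzyloxy)phenyl]-3,4-dimethyloxolane (all-cis), via oxocarbenium ion 14 (not isolated)
Conditions: Et3SiH, BF3·OEt2, CH2Cl2, −78 °C; sat. NaHCO3 at −78 °C
Reagents that add atoms: none
Why: Reductive deoxygenation of a lactol (ionic hydrogenation), in which the cyclic 2-aryl oxocarbenium ion should take hydride from the face opposite the 3-methyl, 4-methyl and 5-aryl groups that all lie on one side, so the new C–H is trans to them and the ring B aryl ends up cis.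

Step 8
Reactants: 15 (2R,3S,4R,5S)-2-[4-(benzyloxy)-3-bromophenyl]-5-[4-(benzyloxy)phenyl]-3,4-dimethyloxolane
Product: 17 1-{2-(benzyloxy)-5-[(2R,3S,4R,5S)-5-[4-(benzyloxy)phenyl]-3,4-dimethyloxolan-2-yl]phenyl}ethan-1-ol (both carbinol epimers), via aryllithium 16 (not isolated)
Conditions: n-BuLi, THF, −78 °C; CH3CHO, −78 °C; H2O
Reagents that add atoms: acetaldehyde, CC=O
Why: Bromine–lithium exchange followed by 1,2-addition to acetaldehyde, where no control at the new carbinol is needed because both epimers converge in step 10.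

Step 9
Reactants: 17 1-{2-(benzyloxy)-5-[(2R,3S,4R,5S)-5-[4-(benzyloxy)phenyl]-3,4-dimethyloxolan-2-yl]phenyl}ethan-1-ol
Product: 18 (2R,3S,4R,5S)-2-[4-(benzyloxy)-3-(1-chloroethyl)phenyl]-5-[4-(benzyloxy)phenyl]-3,4-dimethyloxolane (both chloride epimers)
Conditions: PPh3, NCS (premixed), THF, 0 °C; used crude after filtration
Reagents that add atoms: N-chlorosuccinimide, O=C1CCC(=O)N1Cl
Why: Appel-type chlorination through the alkoxyphosphonium salt runs under neutral conditions, so the acid-labile all-cis oxolane is not exposed to HX.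

Step 10
Reactants: 18 (2R,3S,4R,5S)-2-[4-(benzyloxy)-3-(1-chloroethyl)phenyl]-5-[4-(benzyloxy)phenyl]-3,4-dimethyloxolane; 19 4-(benzyloxy)benzyl chloride
Product: 21 (2R,3S,4R,5S)-2-{4-(benzyloxy)-3-[(2R)-1-[4-(benzyloxy)phenyl]propan-2-yl]phenyl}-5-[4-(benzyloxy)phenyl]-3,4-dimethyloxolane, via benzylzinc chloride 20 (not isolated)
Conditions: 19, Zn dust, LiCl, THF, 25 °C; then 18, NiBr2·diglyme (10 mol %), (S,S)-i-Pr-pybox (13 mol %), DMA/THF, 0 °C
Reagents that add atoms: none
Why: The nickel–benzyl species formed from the pybox–NiBr2 precatalyst and zinc reagent 20 abstracts chlorine from 18 to give a planar benzylic radical at the methyl-bearing carbon, stabilised by ring B, so the configuration of either epimer is erased before the radical is captured by the chiral nickel centre and reductive elimination forms the C(sp3)–C(sp3) bond. The closest known reaction type is the nickel/pybox-catalysed stereoconvergent Negishi coupling of racemic secondary benzylic halides with primary organozinc halides. No ring is closed. The new (R) stereocentre is controlled by the C2-symmetric ligand alone, because the nearest oxolane stereocentre lies four bonds away across ring B. The step needs cross-coupling to outrun β-hydride loss to the styrene and homocoupling of 20, which low temperature, the DMA medium and an excess of 20 should secure. It also needs selectivity for the C–Cl bond, which holds because aryl benzyl ethers and the oxolane C–O bonds are inert to the catalyst.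

Step 11
Reactants: 21 (2R,3S,4R,5S)-2-{4-(benzyloxy)-3-[(2R)-1-[4-(benzyloxy)phenyl]propan-2-yl]phenyl}-5-[4-(benzyloxy)phenyl]-3,4-dimethyloxolane
Product: 22 4-[(2S,3R,4S,5R)-5-{4-hydroxy-3-[(2R)-1-(4-hydroxyphenyl)propan-2-yl]phenyl}-3,4-dimethyloxolan-2-yl]phenol (CNP0232576.2)
Conditions: H2 (1 atm), 10% Pd/C, EtOAc/MeOH, rt
Reagents that add atoms: none
Why: Hydrogenolysis of the three aryl benzyl ethers in neutral solvent should be much faster than cleavage of the dialkyl-type benzylic C–O bonds of the oxolane, and no stereocentre is touched.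

**Compound list**

1 | meso-2,3-dimethylsuccinic acid | C[C@@H](C(=O)O)[C@H](C)C(=O)O | starting material
2 | cis-2,3-dimethylsuccinic anhydride | C[C@@H]1[C@H](C)C(=O)OC1=O | intermediate
3 | 1-(benzyloxy)-4-bromobenzene | Brc1ccc(OCc2ccccc2)cc1 | starting material
4 | [4-(benzyloxy)phenyl]lithium | [Li]c1ccc(OCc2ccccc2)cc1 | intermediate
5 | [4-(benzyloxy)phenyl]zinc triflate | O=S(=O)(O[Zn]c1ccc(OCc2ccccc2)cc1)C(F)(F)F | intermediate
6 | (2S,3R)-4-[4-(benzyloxy)phenyl]-2,3-dimethyl-4-oxobutanoic acid | C[C@@H](C(=O)c1ccc(OCc2ccccc2)cc1)[C@H](C)C(=O)O | intermediate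
7 | methyl (2S,3R)-4-[4-(benzyloxy)phenyl]-2,3-dimethyl-4-oxobutanoate | C[C@@H](C(=O)c1ccc(OCc2ccccc2)cc1)[C@H](C)C(=O)OC | intermediate
8 | methyl (2S,3R,4S)-4-[4-(benzyloxy)phenyl]-4-hydroxy-2,3-dimethylbutanoate | C[C@@H]([C@H](O)c1ccc(OCc2ccccc2)cc1)[C@H](C)C(=O)OC | intermediate
9 | (3S,4R,5S)-5-[4-(benzyloxy)phenyl]-3,4-dimethyloxolan-2-one | C[C@@H]1[C@H](C)C(=O)O[C@@H]1c1ccc(OCc2ccccc2)cc1 | intermediate
10 | 2-bromo-4-iodophenol | Oc1ccc(I)cc1Br | starting material
11 | 1-(benzyloxy)-2-bromo-4-iodobenzene | Brc1cc(I)ccc1OCc1ccccc1 | intermediate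
12 | [4-(benzyloxy)-3-bromophenyl]lithium | [Li]c1ccc(OCc2ccccc2)c(Br)c1 | intermediate
13 | (3S,4R,5S)-2-[4-(benzyloxy)-3-bromophenyl]-5-[4-(benzyloxy)phenyl]-3,4-dimethyloxolan-2-ol | C[C@@H]1[C@H](C)C(O)(c2ccc(OCc3ccccc3)c(Br)c2)O[C@@H]1c1ccc(OCc2ccccc2)cc1 | intermediate
14 | (3S,4R,5S)-2-[4-(benzyloxy)-3-bromophenyl]-5-[4-(benzyloxy)phenyl]-3,4-dimethyl-4,5-dihydro-3H-furan-1-ium (oxocarbenium ion) | C[C@@H]1[C@H](C)C(c2ccc(OCc3ccccc3)c(Br)c2)=[O+][C@@H]1c1ccc(OCc2ccccc2)cc1 | intermediate
15 | (2R,3S,4R,5S)-2-[4-(benzyloxy)-3-bromophenyl]-5-[4-(benzyloxy)phenyl]-3,4-dimethyloxolane | C[C@@H]1[C@H](C)[C@H](c2ccc(OCc3ccccc3)c(Br)c2)O[C@@H]1c1ccc(OCc2ccccc2)cc1 | intermediate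
16 | {2-(benzyloxy)-5-[(2R,3S,4R,5S)-5-[4-(benzyloxy)phenyl]-3,4-dimethyloxolan-2-yl]phenyl}lithium | C[C@@H]1[C@H](C)[C@H](c2ccc(OCc3ccccc3)c([Li])c2)O[C@@H]1c1ccc(OCc2ccccc2)cc1 | intermediate
17 | 1-{2-(benzyloxy)-5-[(2R,3S,4R,5S)-5-[4-(benzyloxy)phenyl]-3,4-dimethyloxolan-2-yl]phenyl}ethan-1-ol (carbinol epimers) | C[C@@H]1[C@H](C)[C@H](c2ccc(OCc3ccccc3)c(C(C)O)c2)O[C@@H]1c1ccc(OCc2ccccc2)cc1 | intermediate
18 | (2R,3S,4R,5S)-2-[4-(benzyloxy)-3-(1-chloroethyl)phenyl]-5-[4-(benzyloxy)phenyl]-3,4-dimethyloxolane (chloride epimers) | C[C@@H]1[C@H](C)[C@H](c2ccc(OCc3ccccc3)c(C(C)Cl)c2)O[C@@H]1c1ccc(OCc2ccccc2)cc1 | intermediate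
19 | 4-(benzyloxy)benzyl chloride | ClCc1ccc(OCc2ccccc2)cc1 | starting material
20 | [4-(benzyloxy)benzyl]zinc chloride | Cl[Zn]Cc1ccc(OCc2ccccc2)cc1 | intermediate
21 | (2R,3S,4R,5S)-2-{4-(benzyloxy)-3-[(2R)-1-[4-(benzyloxy)phenyl]propan-2-yl]phenyl}-5-[4-(benzyloxy)phenyl]-3,4-dimethyloxolane | C[C@@H]1[C@H](C)[C@H](c2ccc(OCc3ccccc3)c([C@H](C)Cc3ccc(OCc4ccccc4)cc3)c2)O[C@@H]1c1ccc(OCc2ccccc2)cc1 | intermediate
22 | 4-[(2S,3R,4S,5R)-5-{4-hydroxy-3-[(2R)-1-(4-hydroxyphenyl)propan-2-yl]phenyl}-3,4-dimethyloxolan-2-yl]phenol | C[C@@H]1[C@H](C)[C@H](c2ccc(O)c([C@H](C)Cc3ccc(O)cc3)c2)O[C@@H]1c1ccc(O)cc1 | target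

**Count and risks**

Total step count: 11. Longest linear sequence: 10 steps (steps 1 to 4 and 6 to 11).

Steps most likely to fail:

Step 10. Ligand control at the ortho-alkoxy benzylic radical may be weak (poor facial selectivity), or β-hydride loss to the styrene and homocoupling of the zinc reagent may consume the partners. The fallback makes the same carbon–carbon connection first as a double bond and sets the centre afterwards. It sets out from alcohol 17: Dess–Martin periodinane (CH2Cl2, NaHCO3) should give the methyl ketone 1-{2-(benzyloxy)-5-[(2R,3S,4R,5S)-5-[4-(benzyloxy)phenyl]-3,4-dimethyloxolan-2-yl]phenyl}ethan-1-one F1. Horner–Wadsworth–Emmons olefination with diethyl [4-(benzyloxy)benzyl]phosphonate (NaH, THF, reflux), then equilibration with catalytic iodine, should give the alkene (2R,3S,4R,5S)-2-{4-(benzyloxy)-3-[(E)-1-[4-(benzyloxy)phenyl]prop-1-en-2-yl]phenyl}-5-[4-(benzyloxy)phenyl]-3,4-dimethyloxolane F2. Asymmetric hydrogenation of this trisubstituted unfunctionalised alkene with [Ir(cod)(t-Bu-PHOX)][B(3,5-(CF3)2C6H3)4] (H2, 50 bar, CH2Cl2; ligand enantiomer chosen for the (R) centre) comes back to the route at 21.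

Step 4. Reagent control may fail to override the Felkin preference of the neighbouring methyl centre (poor facial selectivity, so the 4,5-trans lactone forms alongside 9). The fallback uses the substrate bias and then inverts the carbinol. It sets out from keto ester 7: LiBH(s-Bu)3 (THF, −78 °C) should give, after lactonisation on work-up, the trans lactone (3S,4R,5R)-5-[4-(benzyloxy)phenyl]-3,4-dimethyloxolan-2-one F3. LiOH (THF/H2O) and careful acidification at 0 °C open it to the hydroxy acid (2S,3R,4R)-4-[4-(benzyloxy)phenyl]-4-hydroxy-2,3-dimethylbutanoic acid F4. Mitsunobu lactonisation (PPh3, DIAD, toluene, 0 °C) closes it at once with inversion at the benzylic carbon and comes back at 9.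

Step 7. Hydride delivery to the oxocarbenium ion may lose face selectivity, or the Lewis acid may epimerise a benzylic oxolane centre of the strained all-cis product. The fallback puts the C-2 hydrogen in by catalytic syn-hydrogenation. It sets out from lactol 13: MsCl, Et3N (CH2Cl2, 0 °C) should dehydrate it to the cyclic enol ether (2S,3R)-5-[4-(benzyloxy)-3-bromophenyl]-2-[4-(benzyloxy)phenyl]-3,4-dimethyl-2,3-dihydrofuran F5. Hydrogenation with [Ir(cod)(PCy3)(py)]PF6 (H2, CH2Cl2), which leaves the aryl bromide and benzyl ethers intact, should add hydrogen to the face opposite the C-2 aryl and C-3 methyl groups and come back at 15.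

**Further compounds**

F1 | step 10 | 1-{2-(benzyloxy)-5-[(2R,3S,4R,5S)-5-[4-(benzyloxy)phenyl]-3,4-dimethyloxolan-2-yl]phenyl}ethan-1-one | C[C@@H]1[C@H](C)[C@H](c2ccc(OCc3ccccc3)c(C(C)=O)c2)O[C@@H]1c1ccc(OCc2ccccc2)cc1
F2 | step 10 | (2R,3S,4R,5S)-2-{4-(benzyloxy)-3-[(E)-1-[4-(benzyloxy)phenyl]prop-1-en-2-yl]phenyl}-5-[4-(benzyloxy)phenyl]-3,4-dimethyloxolane | C[C@@H]1[C@H](C)[C@H](c2ccc(OCc3ccccc3)c(/C(C)=C/c3ccc(OCc4ccccc4)cc3)c2)O[C@@H]1c1ccc(OCc2ccccc2)cc1
F3 | step 4 | (3S,4R,5R)-5-[4-(benzyloxy)phenyl]-3,4-dimethyloxolan-2-one | C[C@@H]1[C@H](C)C(=O)O[C@H]1c1ccc(OCc2ccccc2)cc1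
F4 | step 4 | (2S,3R,4R)-4-[4-(benzyloxy)phenyl]-4-hydroxy-2,3-dimethylbutanoic acid | C[C@@H]([C@@H](O)c1ccc(OCc2ccccc2)cc1)[C@H](C)C(=O)O
F5 | step 7 | (2S,3R)-5-[4-(benzyloxy)-3-bromophenyl]-2-[4-(benzyloxy)phenyl]-3,4-dimethyl-2,3-dihydrofuran | C[C@@H]1C(C)=C(c2ccc(OCc3ccccc3)c(Br)c2)O[C@@H]1c1ccc(OCc2ccccc2)cc1
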